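**Plan**

- Retrosynthesis: the enol-ester C–O bond of the seven-membered dienol lactone is cut to an aldehyde acid; the quinone ring is cut between the sulfur-side carbonyl carbon and the benzene ring, giving a 4-aryl-4-hydroxycyclobutenone; the aryl–carbinol bond is cut to an arylmagnesium and a cyclobutenedione; ring A is cut by a retro-Diels–Alder into a 2-arylacrolein and a silyloxydiene.
- Enabling feature: in the quinone ring the N-bearing carbon is bonded to the carbonyl that lies para to the lactone-carbonyl carbon of the benzene ring, and the SO2-bearing carbon to the other carbonyl. A cyclobutenedione whose two alkene carbons carry N and SO2 (thiazine dioxide already fused) holds this pattern, because an aryl nucleophile picks the carbonyl next to the N-bearing carbon.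
- Forward order: ring A by [4+2] cycloaddition and adjustment to the enal acetal; separately the thiazine ring on diethyl squarate and oxidation to the sulfone; union by aryl addition; quinone ring by thermal ring expansion; lactone ring last.
- Stereochemistry: the only stereocentre, the (S)-quaternary carbon bearing methyl and aryl, is set by the catalyst-controlled Diels–Alder reaction and cannot epimerise afterwards.

Key step: step 17

Assumption: the (S)-configured oxazaborolidinium catalyst is taken to expose the Si face at C2 of the 2-arylacrolein (formyl C–H···O binding model); should a test run show the opposite sense, the (R)-catalyst is used with no other change, and any epimer of the cycloadduct at the silyloxy carbon is carried along because that centre is oxidised later.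

**Route**

Step 1
Reactants: 1 4-bromo-2-iodobenzoic acid
Product: 2 tert-butyl 4-bromo-2-iodobenzoate
Conditions: t-BuOC(=NH)CCl3, BF3·OEt2 (cat.), CH2Cl2/cyclohexane, rt
Reagents that add atoms: tert-butyl 2,2,2-trichloroacetimidate, CC(C)(C)OC(=N)C(Cl)(Cl)Cl
Why: Acid-catalysed O-alkylation of the carboxylic acid by the trichloroacetimidate gives the tert-butyl ester, which later withstands the magnesium reagent.

Step 2
Reactants: 2 tert-butyl 4-bromo-2-iodobenzoate
Product: 3 tert-butyl 4-bromo-2-[(E)-2-ethoxyethenyl]benzoate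
Conditions: (E)-EtOCH=CH–Bpin, Pd(PPh3)4 (3 mol%), K2CO3, 1,4-dioxane/H2O, 60 °C
Reagents that add atoms: (E)-2-(2-ethoxyethenyl)-4,4,5,5-tetramethyl-1,3,2-dioxaborolane, CCO/C=C/B1OC(C)(C)C(C)(C)O1
Why: Suzuki–Miyaura coupling in which zerovalent palladium inserts into the C–I bond far faster than into the C–Br bond, so only the iodide is replaced.

Step 3
Reactants: 3 tert-butyl 4-bromo-2-[(E)-2-ethoxyethenyl]benzoate
Product: 4 tert-butyl 4-bromo-2-(2-oxoethyl)benzoate
Conditions: 2 M aq. HCl, THF, rt
Reagents that add atoms: water, O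
Why: Acid-catalysed enol ether hydrolysis (C-protonation, hydration of the oxocarbenium ion) should unmask the arylacetaldehyde while dilute acid at room temperature leaves the tert-butyl ester intact.

Step 4
Reactants: 4 tert-butyl 4-bromo-2-(2-oxoethyl)benzoate
Product: 5 tert-butyl 4-bromo-2-(3-oxoprop-1-en-2-yl)benzoate
Conditions: 37% aq. CH2O, pyrrolidine (10 mol%), EtCO2H (10 mol%), i-PrOH, 45 °C
Reagents that add atoms: formaldehyde, C=O
Why: Amine-catalysed Mannich condensation with formaldehyde and elimination of the amine (organocatalytic α-methylenation of an aldehyde) should give the 2-arylacrolein, which is used at once because such enals dimerise on standing.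

Step 5
Reactants: 6 (E)-2-methylbut-2-enal
Product: 7 tert-butyl(dimethyl){[(1E)-2-methylbuta-1,3-dien-1-yl]oxy}silane
Conditions: TBSOTf, Et3N, Et2O, 0 °C → rt
Reagents that add atoms: tert-butyldimethylsilyl trifluoromethanesulfonate, CC(C)(C)[Si](C)(C)OS(=O)(=O)C(F)(F)F
Why: Soft enolisation, that is O-silylation of the aldehyde and γ-deprotonation by the amine, should give the (E)-1-silyloxydiene.

Step 6
Reactants: 5 tert-butyl 4-bromo-2-(3-oxoprop-1-en-2-yl)benzoate; 7 tert-butyl(dimethyl){[(1E)-2-methylbuta-1,3-dien-1-yl]oxy}silane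
Product: 8 tert-butyl 4-bromo-2-[(1R,2R)-2-{[tert-butyl(dimethyl)silyl]oxy}-1-formyl-3-methylcyclohex-3-en-1-yl]benzoate
Conditions: (S)-B-(o-tolyl)-diphenylprolinol oxazaborolidine (20 mol%), Tf2NH (18 mol%), CH2Cl2, −78 → −40 °C
Reagents that add atoms: none
Why: Lewis-acid-catalysed Diels–Alder reaction in which the silyloxy terminus of the diene bonds to the aryl-bearing carbon of the enal, the formyl group is endo, and the boron-bound aldehyde is shielded on one face by a catalyst phenyl group so that the diene adds to the Si face at C2 and sets the quaternary stereocentre as (R); the silyloxy-bearing centre follows from the endo transition state and is erased in step 9.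

Step 7
Reactants: 8 tert-butyl 4-bromo-2-[(1R,2R)-2-{[tert-butyl(dimethyl)silyl]oxy}-1-formyl-3-methylcyclohex-3-en-1-yl]benzoate
Product: 10 tert-butyl 4-bromo-2-[(1S,2R)-2-{[tert-butyl(dimethyl)silyl]oxy}-1,3-dimethylcyclohex-3-en-1-yl]benzoate, via tosylhydrazone 9 (not isolated)
Conditions: TsNHNH2, EtOH, rt; then catecholborane, CHCl3, 0 °C; NaOAc·3H2O, 60 °C
Reagents that add atoms: none
Why: Hydroboration of the aldehyde tosylhydrazone followed by acetate-induced loss of sulfinate and dinitrogen (Caglioti-type deoxygenation) should turn the neopentyl formyl group into methyl without touching ester, aryl bromide, alkene or silyl ether; the descriptor at C1 changes from R to S only because the priorities change.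

Step 8
Reactants: 10 tert-butyl 4-bromo-2-[(1S,2R)-2-{[tert-butyl(dimethyl)silyl]oxy}-1,3-dimethylcyclohex-3-en-1-yl]benzoate
Product: 11 tert-butyl 4-bromo-2-[(1S,2R)-2-hydroxy-1,3-dimethylcyclohex-3-en-1-yl]benzoate
Conditions: HF·pyridine, pyridine, THF, 0 °C → rt
Reagents that add atoms: none
Why: Fluoride cleaves the Si–O bond under buffered acidic conditions, which avoid a free alkoxide that could lactonise onto the neighbouring tert-butyl ester.

Step 9
Reactants: 11 tert-butyl 4-bromo-2-[(1S,2R)-2-hydroxy-1,3-dimethylcyclohex-3-en-1-yl]benzoate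
Product: 12 tert-butyl 4-bromo-2-[(1S)-1,3-dimethyl-2-oxocyclohex-3-en-1-yl]benzoate
Conditions: Dess–Martin periodinane, CH2Cl2, rt
Reagents that add atoms: none
Why: Dess–Martin oxidation of the secondary allylic alcohol should give the enone and removes the stereocentre at C2.

Step 10
Reactants: 12 tert-butyl 4-bromo-2-[(1S)-1,3-dimethyl-2-oxocyclohex-3-en-1-yl]benzoate
Product: 14 tert-butyl 4-bromo-2-[(1S)-1,3-dimethyl-2-{[(trifluoromethyl)sulfonyl]oxy}cyclohex-2-en-1-yl]benzoate, via lithium enolate 13 (not isolated)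
Conditions: LiBH(s-Bu)3, THF, −78 °C; then N-(5-chloro-2-pyridyl)triflimide, −78 → 0 °C; aq. NH4Cl
Reagents that add atoms: N-(5-chloropyridin-2-yl)bis(trifluoromethanesulfonyl)imide, FC(F)(F)S(=O)(=O)N(c1ccc(Cl)cn1)S(=O)(=O)C(F)(F)F
Why: Conjugate hydride addition of the bulky borohydride to the β-unsubstituted enone (1,2-attack is blocked by the adjacent quaternary carbon) gives a regiodefined lithium enolate that is O-sulfonylated to the vinyl triflate.

Step 11
Reactants: 14 tert-butyl 4-bromo-2-[(1S)-1,3-dimethyl-2-{[(trifluoromethyl)sulfonyl]oxy}cyclohex-2-en-1-yl]benzoate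
Product: 15 tert-butyl 4-bromo-2-[(1S)-2-formyl-1,3-dimethylcyclohex-2-en-1-yl]benzoate
Conditions: CO (3 atm), Bu3SnH (slow addition), Pd(PPh3)4 (5 mol%), LiCl, THF, 50 °C
Reagents that add atoms: carbon monoxide, [C-]#[O+]
Why: Palladium-catalysed reductive carbonylation (oxidative addition to the vinyl triflate, CO insertion, hydride transfer from tin) should give the enal, since under CO at 50 °C zerovalent palladium reacts with a vinyl triflate much faster than with an aryl bromide.

Step 12
Reactants: 15 tert-butyl 4-bromo-2-[(1S)-2-formyl-1,3-dimethylcyclohex-2-en-1-yl]benzoate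
Product: 16 tert-butyl 4-bromo-2-[(1S)-2-(dimethoxymethyl)-1,3-dimethylcyclohex-2-en-1-yl]benzoate
Conditions: HC(OMe)3, PPTS (cat.), MeOH, rt
Reagents that add atoms: trimethyl orthoformate, COC(OC)OC
Why: Acid-catalysed acetalisation with the orthoformate as methoxy source and water scavenger protects the aldehyde against the organomagnesium reagent.

Step 13
Reactants: 17 cysteamine
Product: 19 2-[(2,4-dimethoxybenzyl)amino]ethane-1-thiol, via thiazolidine 18 (not isolated)
Conditions: 2,4-(MeO)2C6H3CHO, EtOH, rt; then NaBH4, 0 → 60 °C, under N2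
Reagents that add atoms: 2,4-dimethoxybenzaldehyde, COc1ccc(C=O)c(OC)c1
Why: Condensation gives the thiazolidine, whose ring-opened iminium form is reduced by borohydride (reductive amination), placing an acid-labile benzyl group on nitrogen so that no N–H quenches the aryl nucleophile in step 16.

Step 14
Reactants: 19 2-[(2,4-dimethoxybenzyl)amino]ethane-1-thiol; 20 diethyl squarate
Product: 22 4-(2,4-dimethoxybenzyl)-3,4-dihydro-2H-cyclobuta[b][1,4]thiazine-5,6-dione, via squaramate thiol 21 (not isolated)
Conditions: Et3N, EtOH, rt → 60 °C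
Reagents that add atoms: none
Why: Two successive addition–elimination reactions at the vinylogous ester carbons of the squarate, first by the secondary amine and then intramolecularly by the thiolate, should close the six-membered thiazine ring.

Step 15
Reactants: 22 4-(2,4-dimethoxybenzyl)-3,4-dihydro-2H-cyclobuta[b][1,4]thiazine-5,6-dione
Product: 24 4-(2,4-dimethoxybenzyl)-3,4-dihydro-2H-cyclobuta[b][1,4]thiazine-5,6-dione 1,1-dioxide, via sulfoxide 23 (not isolated)
Conditions: mCPBA (2.2 equiv), CH2Cl2, 0 °C → rt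
Reagents that add atoms: 3-chloroperoxybenzoic acid, OOC(=O)c1cccc(Cl)c1
Why: Peracid oxidation of the sulfide through the sulfoxide to the sulfone; the tertiary vinylogous amide nitrogen and the electron-poor alkene are not expected to be oxidised.

Step 16
Reactants: 16 tert-butyl 4-bromo-2-[(1S)-2-(dimethoxymethyl)-1,3-dimethylcyclohex-2-en-1-yl]benzoate; 24 4-(2,4-dimethoxybenzyl)-3,4-dihydro-2H-cyclobuta[b][1,4]thiazine-5,6-dione 1,1-dioxide
Product: 26 tert-butyl 2-[(1S)-2-(dimethoxymethyl)-1,3-dimethylcyclohex-2-en-1-yl]-4-[4-(2,4-dimethoxybenzyl)-5-hydroxy-1,1-dioxido-6-oxo-3,4,5,6-tetrahydro-2H-cyclobuta[b][1,4]thiazin-5-yl]benzoate (both carbinol epimers), via arylmagnesium chloride 25 (not isolated)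
Conditions: i-PrMgCl·LiCl, THF, −15 → 0 °C; then add to 24, THF, −78 → −40 °C; aq. NH4Cl
Reagents that add atoms: none
Why: Bromine–magnesium exchange with the LiCl-complexed Grignard reagent is tolerated by the tert-butyl ester and the acetal, and the arylmagnesium should add 1,2 to C5=O, the carbonyl on the nitrogen-bearing carbon and the only one not deactivated by vinylogous amide conjugation; the carbinol epimers converge in step 17.

Step 17
Reactants: 26 tert-butyl 2-[(1S)-2-(dimethoxymethyl)-1,3-dimethylcyclohex-2-en-1-yl]-4-[4-(2,4-dimethoxybenzyl)-5-hydroxy-1,1-dioxido-6-oxo-3,4,5,6-tetrahydro-2H-cyclobuta[b][1,4]thiazin-5-yl]benzoate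
Product: 29 tert-butyl 4-(2,4-dimethoxybenzyl)-7-[(1S)-2-(dimethoxymethyl)-1,3-dimethylcyclohex-2-en-1-yl]-5,10-dioxo-3,4,5,10-tetrahydro-2H-naphtho[2,3-b][1,4]thiazine-8-carboxylate 1,1-dioxide, via vinylketene 27 (not isolated), via hydroquinone 28 (not isolated)
Conditions: p-xylene (degassed), 140 °C; then Ag2O, rt
Reagents that add atoms: none
Why: Heating opens the cyclobutenone by conrotatory four-electron electrocyclic cleavage of the carbinol–carbonyl bond, the hydroxyl rotating outward so that the aryl group ends cis to the ketene in 27; six-electron electrocyclisation of the ketene carbon onto an ortho carbon of the benzoate ring, tautomerisation to hydroquinone 28 and oxidation by Ag2O then give quinone 29. The closest known reaction type is the Moore rearrangement of squarate-derived 4-aryl-4-hydroxycyclobutenones to naphthoquinones, which is documented for 3-amino members of the class. The one ring formed, the six-membered quinone ring, closes by this thermally allowed disrotatory 6π electrocyclisation, which makes the single new C–C bond between the ketene carbon and C5 of the benzoate. No stereocentre is created: the carbinol centre becomes a carbonyl carbon and the quaternary centre of ring A is remote and cannot epimerise. Two selectivities are needed: outward rotation of the hydroxyl, which the donor oxygen secures, and closure at C5 and not at C3, which the tertiary alkyl group on C2 secures because C3 is flanked by it; the N/S orientation needs no control here because the carbinol carbon of 26 is already bonded to the nitrogen-bearing alkene carbon. The sulfonyl group on the ketene α-carbon should make the ketene more electrophilic and favour closure, although together with the amino group it may slow the ring opening, hence 140 °C.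

Step 18
Reactants: 29 tert-butyl 4-(2,4-dimethoxybenzyl)-7-[(1S)-2-(dimethoxymethyl)-1,3-dimethylcyclohex-2-en-1-yl]-5,10-dioxo-3,4,5,10-tetrahydro-2H-naphtho[2,3-b][1,4]thiazine-8-carboxylate 1,1-dioxide
Product: 30 7-[(1S)-2-formyl-1,3-dimethylcyclohex-2-en-1-yl]-5,10-dioxo-3,4,5,10-tetrahydro-2H-naphtho[2,3-b][1,4]thiazine-8-carboxylic acid 1,1-dioxide
Conditions: TFA/CH2Cl2 (1:1), H2O (5 equiv), anisole, rt → 40 °C
Reagents that add atoms: water, O
Why: Acidolysis in one operation: the tert-butyl ester loses isobutene, the acetal is hydrolysed, and the 2,4-dimethoxybenzyl group leaves the protonated vinylogous amide as a benzylic cation that anisole traps.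

Step 19
Reactants: 30 7-[(1S)-2-formyl-1,3-dimethylcyclohex-2-en-1-yl]-5,10-dioxo-3,4,5,10-tetrahydro-2H-naphtho[2,3-b][1,4]thiazine-8-carboxylic acid 1,1-dioxide
Product: 32 target CNP0348176.1, the (S)-configured dienol lactone, via mixed trifluoroacetic anhydride 31 (not isolated)
Conditions: (CF3CO)2O, CH2Cl2 (high dilution), 0 °C → rt; aq. NaHCO3 work-up
Reagents that add atoms: none
Why: The acid is activated as its mixed trifluoroacetic anhydride, the aldehyde oxygen attacks the aroyl carbon to give a seven-membered acyloxy-allyl cation, and loss of the γ-proton gives the dienol lactone (enol lactonisation of an aldehyde acid, vinylogous case); any trifluoroacetyl group on nitrogen or on a dienol oxygen should be removed by the bicarbonate work-up.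

**Compound list**

1 | 4-bromo-2-iodobenzoic acid | OC(=O)c1ccc(Br)cc1I | starting material
2 | tert-butyl 4-bromo-2-iodobenzoate | CC(C)(C)OC(=O)c1ccc(Br)cc1I | intermediate
3 | tert-butyl 4-bromo-2-[(E)-2-ethoxyethenyl]benzoate | CCO/C=C/c1cc(Br)ccc1C(=O)OC(C)(C)C | intermediate
4 | tert-butyl 4-bromo-2-(2-oxoethyl)benzoate | O=CCc1cc(Br)ccc1C(=O)OC(C)(C)C | intermediate
5 | tert-butyl 4-bromo-2-(3-oxoprop-1-en-2-yl)benzoate (2-arylacrolein) | C=C(C=O)c1cc(Br)ccc1C(=O)OC(C)(C)C | intermediate
6 | (E)-2-methylbut-2-enal | C/C=C(\C)C=O | starting material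
7 | tert-butyl(dimethyl){[(1E)-2-methylbuta-1,3-dien-1-yl]oxy}silane | C=C/C(C)=C/O[Si](C)(C)C(C)(C)C | intermediate
8 | tert-butyl 4-bromo-2-[(1R,2R)-2-{[tert-butyl(dimethyl)silyl]oxy}-1-formyl-3-methylcyclohex-3-en-1-yl]benzoate (formyl and silyloxy cis) | O=C[C@@]1(c2cc(Br)ccc2C(=O)OC(C)(C)C)CCC=C(C)[C@H]1O[Si](C)(C)C(C)(C)C | intermediate
9 | (E)-N-tosylhydrazone of aldehyde 8, ring stereocentres unchanged | Cc1ccc(cc1)S(=O)(=O)N/N=C/[C@@]1(c2cc(Br)ccc2C(=O)OC(C)(C)C)CCC=C(C)[C@H]1O[Si](C)(C)C(C)(C)C | intermediate (not isolated)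
10 | tert-butyl 4-bromo-2-[(1S,2R)-2-{[tert-butyl(dimethyl)silyl]oxy}-1,3-dimethylcyclohex-3-en-1-yl]benzoate | C[C@@]1(c2cc(Br)ccc2C(=O)OC(C)(C)C)CCC=C(C)[C@H]1O[Si](C)(C)C(C)(C)C | intermediate
11 | tert-butyl 4-bromo-2-[(1S,2R)-2-hydroxy-1,3-dimethylcyclohex-3-en-1-yl]benzoate | C[C@@]1(c2cc(Br)ccc2C(=O)OC(C)(C)C)CCC=C(C)[C@H]1O | intermediate
12 | tert-butyl 4-bromo-2-[(1S)-1,3-dimethyl-2-oxocyclohex-3-en-1-yl]benzoate | C[C@@]1(c2cc(Br)ccc2C(=O)OC(C)(C)C)CCC=C(C)C1=O | intermediate
13 | lithium (6S)-6-[5-bromo-2-(tert-butoxycarbonyl)phenyl]-2,6-dimethylcyclohex-1-en-1-olate | C[C@@]1(c2cc(Br)ccc2C(=O)OC(C)(C)C)CCCC(C)=C1[O-].[Li+] | intermediate (not isolated)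
14 | tert-butyl 4-bromo-2-[(1S)-1,3-dimethyl-2-{[(trifluoromethyl)sulfonyl]oxy}cyclohex-2-en-1-yl]benzoate | C[C@@]1(c2cc(Br)ccc2C(=O)OC(C)(C)C)CCCC(C)=C1OS(=O)(=O)C(F)(F)F | intermediate
15 | tert-butyl 4-bromo-2-[(1S)-2-formyl-1,3-dimethylcyclohex-2-en-1-yl]benzoate | C[C@@]1(c2cc(Br)ccc2C(=O)OC(C)(C)C)CCCC(C)=C1C=O | intermediate
16 | tert-butyl 4-bromo-2-[(1S)-2-(dimethoxymethyl)-1,3-dimethylcyclohex-2-en-1-yl]benzoate | C[C@@]1(c2cc(Br)ccc2C(=O)OC(C)(C)C)CCCC(C)=C1C(OC)OC | intermediate
17 | cysteamine (2-aminoethane-1-thiol) | NCCS | starting material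
18 | 2-(2,4-dimethoxyphenyl)-1,3-thiazolidine (racemic) | COc1ccc(C2NCCS2)c(OC)c1 | intermediate (not isolated)
19 | 2-[(2,4-dimethoxybenzyl)amino]ethane-1-thiol | COc1ccc(CNCCS)c(OC)c1 | intermediate
20 | diethyl squarate (3,4-diethoxycyclobut-3-ene-1,2-dione) | CCOC1=C(OCC)C(=O)C1=O | starting material
21 | 3-[(2,4-dimethoxybenzyl)(2-sulfanylethyl)amino]-4-ethoxycyclobut-3-ene-1,2-dione | CCOC1=C(N(CCS)Cc2ccc(OC)cc2OC)C(=O)C1=O | intermediate (not isolated)
22 | 4-(2,4-dimethoxybenzyl)-3,4-dihydro-2H-cyclobuta[b][1,4]thiazine-5,6-dione (thiazine fused to the alkene of a cyclobutenedione; C5=O is on the N-bearing carbon) | O=C1C(=O)C2=C1N(Cc1ccc(OC)cc1OC)CCS2 | intermediate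
23 | 4-(2,4-dimethoxybenzyl)-3,4-dihydro-2H-cyclobuta[b][1,4]thiazine-5,6-dione 1-oxide (racemic sulfoxide) | O=C1C(=O)C2=C1N(Cc1ccc(OC)cc1OC)CCS2=O | intermediate (not isolated)
24 | 4-(2,4-dimethoxybenzyl)-3,4-dihydro-2H-cyclobuta[b][1,4]thiazine-5,6-dione 1,1-dioxide | O=C1C(=O)C2=C1N(Cc1ccc(OC)cc1OC)CCS2(=O)=O | intermediate
25 | {4-(tert-butoxycarbonyl)-3-[(1S)-2-(dimethoxymethyl)-1,3-dimethylcyclohex-2-en-1-yl]phenyl}magnesium chloride (LiCl complex) | C[C@@]1(c2cc([Mg]Cl)ccc2C(=O)OC(C)(C)C)CCCC(C)=C1C(OC)OC | intermediate (not isolated)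
26 | tert-butyl 2-[(1S)-2-(dimethoxymethyl)-1,3-dimethylcyclohex-2-en-1-yl]-4-[4-(2,4-dimethoxybenzyl)-5-hydroxy-1,1-dioxido-6-oxo-3,4,5,6-tetrahydro-2H-cyclobuta[b][1,4]thiazin-5-yl]benzoate (4-aryl-4-hydroxycyclobutenone, carbinol carbon bonded to the N-bearing alkene carbon; both carbinol epimers) | C[C@@]1(c2cc(C3(O)C(=O)C4=C3N(Cc3ccc(OC)cc3OC)CCS4(=O)=O)ccc2C(=O)OC(C)(C)C)CCCC(C)=C1C(OC)OC | intermediate
27 | (Z)-3-[aryl(hydroxy)methylidene]-4-(2,4-dimethoxybenzyl)-2-(oxomethylidene)thiomorpholine 1,1-dioxide, aryl = 4-(tert-butoxycarbonyl)-3-[(1S)-2-(dimethoxymethyl)-1,3-dimethylcyclohex-2-en-1-yl]phenyl, aryl cis to the ketene | O=C=C1/C(=C(/O)c2ccc(C(=O)OC(C)(C)C)c(c2)[C@]2(C)CCCC(C)=C2C(OC)OC)N(Cc2ccc(OC)cc2OC)CCS1(=O)=O | intermediate (not isolated)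
28 | 5,10-dihydroxy (naphthalene-1,4-diol) form of 29 | COC(OC)C1=C(C)CCC[C@]1(c1cc2c(O)c3N(Cc4ccc(OC)cc4OC)CCS(=O)(=O)c3c(O)c2cc1C(=O)OC(C)(C)C)C | intermediate (not isolated)
29 | tert-butyl 4-(2,4-dimethoxybenzyl)-7-[(1S)-2-(dimethoxymethyl)-1,3-dimethylcyclohex-2-en-1-yl]-5,10-dioxo-3,4,5,10-tetrahydro-2H-naphtho[2,3-b][1,4]thiazine-8-carboxylate 1,1-dioxide | COC(OC)C1=C(C)CCC[C@]1(c1cc2C(=O)C3=C(C(=O)c2cc1C(=O)OC(C)(C)C)S(=O)(=O)CCN3Cc1ccc(OC)cc1OC)C | intermediate
30 | 7-[(1S)-2-formyl-1,3-dimethylcyclohex-2-en-1-yl]-5,10-dioxo-3,4,5,10-tetrahydro-2H-naphtho[2,3-b][1,4]thiazine-8-carboxylic acid 1,1-dioxide | O=CC1=C(C)CCC[C@]1(c1cc2C(=O)C3=C(C(=O)c2cc1C(=O)O)S(=O)(=O)CCN3)C | intermediate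
31 | mixed anhydride of acid 30 with trifluoroacetic acid | O=CC1=C(C)CCC[C@]1(c1cc2C(=O)C3=C(C(=O)c2cc1C(=O)OC(=O)C(F)(F)F)S(=O)(=O)CCN3)C | intermediate (not isolated)
32 | CNP0348176.1: thiazine-dioxide-fused naphthoquinone whose C8 carboxyl forms a seven-membered enol lactone with the exocyclic enol carbon of ring A; ring A is a 1,3-dimethylcyclohexene with the ring alkene at C3=C4 and an (S)-quaternary carbon bearing methyl and the arene | CC1=CCC[C@]2(C)C1=COC(=O)c1cc3c(cc12)C(=O)C1=C(C3=O)S(=O)(=O)CCN1 | target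

**Count and risks**

Total: 19 steps. Longest linear sequence: 15 steps (steps 1–4, 6–12, 16–19); steps 5 and 13–15 make the two side fragments.

Steps most likely to fail:

1. Step 17. Push–pull conjugation between the amino group and the sulfonyl and carbonyl groups may stabilise the cyclobutenone so much that ring opening becomes slower than thermal degradation (loss of methanol from the acetal, cleavage of the tert-butyl ester). The fallback runs the ring expansion at the sulfide oxidation level, where both ring substituents are donors as in well-documented cases. It sets out from 16 and 22: 16 is converted into the arylmagnesium 25 as in step 16 and added to 22 at −78 °C; nitrogen being the stronger donor, the carbonyl on the N-bearing carbon remains the more electrophilic, which should give tert-butyl 2-[(1S)-2-(dimethoxymethyl)-1,3-dimethylcyclohex-2-en-1-yl]-4-[4-(2,4-dimethoxybenzyl)-5-hydroxy-6-oxo-3,4,5,6-tetrahydro-2H-cyclobuta[b][1,4]thiazin-5-yl]benzoate F1. Thermolysis in toluene or p-xylene and oxidation with Ag2O should give tert-butyl 4-(2,4-dimethoxybenzyl)-7-[(1S)-2-(dimethoxymethyl)-1,3-dimethylcyclohex-2-en-1-yl]-5,10-dioxo-3,4,5,10-tetrahydro-2H-naphtho[2,3-b][1,4]thiazine-8-carboxylate F2. Sulfur-selective oxidation (Na2WO4 cat., 30% H2O2, buffered MeOH/EtOAc), which spares the tetrasubstituted ring A alkene, then rejoins the route at 29.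

2. Step 6. The strongly Lewis-acidic catalyst may desilylate or oligomerise the silyl dienol ether, the 2-arylacrolein may polymerise, or facial selectivity may be eroded by the twisted ortho-substituted aryl group. The fallback separates bond formation from stereocontrol. It sets out from 5 and 7: heating without catalyst (toluene, 80 °C, trace BHT) should give racemic tert-butyl 4-bromo-2-[(1RS,2RS)-2-{[tert-butyl(dimethyl)silyl]oxy}-1-formyl-3-methylcyclohex-3-en-1-yl]benzoate F3. The enantiomers are separated by preparative chromatography on a chiral stationary phase, and the (1R,2R) enantiomer re-enters the route as 8.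

3. Step 19. Intermolecular acyl transfer (trifluoroacetylation of the dienol oxygen or of N–H) or reversion by adventitious water may outrun closure of the seven-membered ring. The fallback replaces the cationic closure by an anionic one. It sets out from 30: EDC·HCl and pentafluorophenol in CH2Cl2 should give the pentafluorophenyl ester of 30 F4. DBU (2.2 equiv) in dilute MeCN then generates the dienolate by γ-deprotonation of the enal, and its oxygen is acylated intramolecularly with loss of pentafluorophenol, which rejoins the route at 32.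

**Further compounds**

F1 | step 17 | tert-butyl 2-[(1S)-2-(dimethoxymethyl)-1,3-dimethylcyclohex-2-en-1-yl]-4-[4-(2,4-dimethoxybenzyl)-5-hydroxy-6-oxo-3,4,5,6-tetrahydro-2H-cyclobuta[b][1,4]thiazin-5-yl]benzoate | C[C@@]1(c2cc(C3(O)C(=O)C4=C3N(Cc3ccc(OC)cc3OC)CCS4)ccc2C(=O)OC(C)(C)C)CCCC(C)=C1C(OC)OC
F2 | step 17 | tert-butyl 4-(2,4-dimethoxybenzyl)-7-[(1S)-2-(dimethoxymethyl)-1,3-dimethylcyclohex-2-en-1-yl]-5,10-dioxo-3,4,5,10-tetrahydro-2H-naphtho[2,3-b][1,4]thiazine-8-carboxylate | COC(OC)C1=C(C)CCC[C@]1(c1cc2C(=O)C3=C(C(=O)c2cc1C(=O)OC(C)(C)C)SCCN3Cc1ccc(OC)cc1OC)C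
F3 | step 6 | racemic tert-butyl 4-bromo-2-[(1RS,2RS)-2-{[tert-butyl(dimethyl)silyl]oxy}-1-formyl-3-methylcyclohex-3-en-1-yl]benzoate | O=C[C@@]1(c2cc(Br)ccc2C(=O)OC(C)(C)C)CCC=C(C)[C@H]1O[Si](C)(C)C(C)(C)C.O=C[C@]1(c2cc(Br)ccc2C(=O)OC(C)(C)C)CCC=C(C)[C@@H]1O[Si](C)(C)C(C)(C)C
F4 | step 19 | pentafluorophenyl 7-[(1S)-2-formyl-1,3-dimethylcyclohex-2-en-1-yl]-5,10-dioxo-3,4,5,10-tetrahydro-2H-naphtho[2,3-b][1,4]thiazine-8-carboxylate 1,1-dioxide | O=CC1=C(C)CCC[C@]1(c1cc2C(=O)C3=C(C(=O)c2cc1C(=O)Oc1c(F)c(F)c(F)c(F)c1F)S(=O)(=O)CCN3)C
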